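All positions are numbered as in abietane (rings A and B: C1–C10; ring C: C8, C9, C11–C14; C19 is the carboxyl carbon on C4, C20 the carbon on C10; α is the face of H-5).

## Analysis of the target

The target is an abietane 19,20-olide. Ring C is a benzene ring without hydrogen (ring fusion at C8 and C9, OH at C11 and C14, OMe at C12, isopropyl at C13). Ring B carries an aryl ketone at C7, ring A is a cyclohexane, and a δ-lactone ties the C19 carboxyl on C4 to the C20 oxymethylene on C10. The stereocentres C4, C5 and C10 are contiguous, (4S,5R,10R): H-5 is α and trans to C20, and C19 and C20 are both β and 1,3-diaxial on ring A, as the lactone bridge demands. The 11,14-hydroquinone is air-sensitive and should be uncovered last, and the lactone rules out strong aqueous base late in the route. The difficulties are the two quaternary carbons C4 and C10 that flank C5, the oxidised angular carbon C20, and the crowding between the C11 oxygen and C1/C20. The plan rests on C4: a quaternary carbon that bears a carboxyl and is bonded to C3 is the product pattern of an ester-enolate Claisen rearrangement with C3–C4 as the new bond and C1=C2 as the transposed alkene. If the ester oxygen sits on C1, the allyl ester is a six-membered lactone closed through C10 and C5, and the rearrangement converts that lactone into ring A.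

## Retrosynthetic reasoning

31 from 30 from 29. The two O–CH3 bonds at C11 and C14 are cut, not the one at C12: the para pair is what a one-electron oxidant turns into quinone 30, while the C12 methoxy group survives as a vinylogous ester. Reduction of 30 gives hydroquinone 31. Ring C can therefore travel as a robust trimethyl ether from the second step on.

29 from 28. The C7 carbonyl is taken back to a benzylic methylene. A ketone at C7 would deactivate the arene for the closure of ring B and would offer a second enolisable site in the key step. Forward, C7 is the only benzylic CH2 and is activated by the ortho and para methoxy groups.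

28 from 27, 26 and 25. The lactone is opened at the C19 acyl–oxygen bond to hydroxy acid 27. Its C20 carbinol comes from the C20 methyl ester of 26 by hydride reduction, which is selective because C19 is then a carboxylate. The C1–C2 single bond of 26 comes from the alkene of 25. Keeping C20 at the ester level means it needs no protecting group and has no α-hydrogen.

25 from 23 through salt 24. The absolute configuration is chosen by resolution at the first carboxylic acid of the sequence, which is a single racemic diastereomer.

23 from 20 through 22 and 21 (key disconnection). C3–C4 is cut and C1 is rejoined to the oxygen of C19, which gives the 1-vinyl 19,1-lactone 20. C4 is the only carbon where the Claisen pattern fits, and because C1 and C4 are linked through C10–C5 the allyl ester is a δ-lactone. The gain is that the quaternary C4 arises from an enolisable tertiary centre whose configuration is irrelevant, and ring A closes in the same event. Forward, only C4 may be enolised, and C3 must reach the α face of C4, which the configuration at C1 decides.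

20 from 17 and 18 through 19. The lactone C–O bond and C1–C2 are cut: vinylmagnesium bromide 18 adds to the C10 aldehyde of 17, and the resulting 5-hydroxy ester 19 closes to the lactone. The addition must place the vinyl group anti to the C10 ester.

17 from 12, 13 and 14 through 15 and 16. C4–C5 and C10–C1 are cut in one operation. Enoate 12 accepts the enolate 15 of tert-butyl propanoate 13 at C5, and the benzylic ester enolate 16 is formylated by ethyl formate 14 at C10, anti to the new side chain. This sets C5 and C10 relative to each other and puts the C10 ester cis to the C4 carbon, as the final lactone requires.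

12 from 11 and 9 through 10. C10–C20 is cut: the ester carbon is introduced by palladium-catalysed alkoxycarbonylation of enol triflate 11 of tetralone 9.

9 from 8, 7, 5 and 6. C9–C10 and C7–C8 are cut (Haworth sequence). Succinic anhydride 6 acylates arene 5 at the future C8, the most nucleophilic free position; the ketone of 7 is removed to give 8; and the acid closes onto the only remaining aromatic position.

5 from 4, 1 and 2 through 3. C13–C15 is cut: the position of 1,2,4-trimethoxybenzene 1 between two methoxy groups is lithiated to 3, acetone 2 is added, and carbinol 4 is deoxygenated.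

## Alternatives that were turned down

Alternative 1: C8–C9 and C11–C12 are disconnected, so ring B and the arene form together from precursor A2, a 6-acyl-3-methoxy-2-pyrone tied through C7–C6–C5 to a ring A lactone whose quaternary C10 carries an alkynyl pinacolboronate. Forward, the pyrone is the diene in an intramolecular Diels–Alder reaction with the alkyne; the bridged adduct loses its lactone bridge by decarboxylative cycloreversion and gives arylboronate A1.
- For: it is convergent, the tether fixes the arene regiochemistry, and the C7 ketone, the C12 methoxy group and a C–B bond at C11 are in place. It is stronger than the chosen route in that C7 never needs a benzylic oxidation.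
- Against: A1 still lacks the C13 isopropyl group and the C14 oxygen, which would have to go onto a ring deactivated by the aryl ketone. A2 already contains ring A, the 19,20-lactone and all three stereocentres, including a propargylic quaternary C10, so the stereochemical problems are only moved into the synthesis of A2.
- Comparison: the chosen route is less convergent, but it has the full ring C pattern after two steps and uses its key step to create C4 by relay of configuration.

Alternative 2: C7–C8 and C9–C10 are disconnected. Ring B comes from a [4+2] cycloaddition of diene A4, a 1-vinylcyclohexene with a tetrasubstituted C5=C10 bond and C4 already quaternary, with quinone A5 at its unsubstituted edge. The ene-dione adduct tautomerises to hydroquinone A3, with C10 quaternary and a C5=C6 double bond left.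
- For: step economy and convergence are clearly better than in the chosen route. Ring C arrives at the right oxidation level, so no ether cleavage or final redox pair is needed, and C9–C10 forms without enolate chemistry next to the C11 oxygen.
- Against: the diene terminus C10 is fully substituted, so the cycloaddition is slow and diene isomerisation can compete. The face of C10 is decided only by the remote C4 centre, although C20 must end cis to C19. The orientation of the unsymmetrical quinone, which decides whether the methoxy group ends at C12 or C13, rests on a modest electronic bias. A3 still needs a trans-selective reduction of C5=C6 and an oxidation at C7 beside a free hydroquinone.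
- Comparison: the chosen route is longer, but it sets C5 and C10 together by anti trapping of an enolate, fixes the arene regiochemistry by construction and transfers configuration to C4.

Alternative 3: no skeletal bond is disconnected. Rings A–C and the centres C4, C5 and C10 are taken from podocarpic acid A8, and the strategic bond is C20–O. Forward, the C11 phenol of an elaborated podocarpate becomes the diethylhydrosilyl ether A7; a catalytic intramolecular dehydrogenative silylation of a C20–H bond closes oxasilinane A6 (O11–Si–C20); oxidation of the C–Si bond gives the C20 carbinol, which lactonises with the C19 ester.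
- For: the absolute configuration comes from the chiral pool, which is stronger than the resolution in the chosen route, and no skeletal C–C bond has to be made.
- Against: A8 has oxygen only at C12, so the C11 and C14 oxygens, the C13 isopropyl group and the C7 ketone all need arene or benzylic functionalisation. The silylation must pick a primary C–H of a neopentyl-type methyl group over the C1 methylene hydrogens at similar distance. A silicon tether on a phenol oxygen is more labile than the alcohol-derived tethers for which this reaction type is best established.
- Comparison: the chosen route starts from simple achiral materials, carries C20 at the carboxyl level from the carbonylation onwards and has the ring C pattern from the start.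

Key step: step 10

Assumption: compounds 16, 17 and 19–23 are racemic (17, 19 and 20 as both C4 epimers); their SMILES show the enantiomer that is kept after step 11.

## Route

Step 1
Reactants: 1 1,2,4-trimethoxybenzene; 2 acetone
Product: 4 2-(2,3,6-trimethoxyphenyl)propan-2-ol, via (2,3,6-trimethoxyphenyl)lithium 3 (not isolated)
Conditions: n-BuLi, THF, 0 °C; 2, −78 °C to rt; aq. NH4Cl
Reagents that add atoms: none
Why: Directed ortho-lithiation takes the hydrogen flanked by two methoxy groups (the future C13), and the aryllithium adds to the ketone (1,2-addition) to give the tertiary benzylic alcohol.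

Step 2
Reactants: 4 2-(2,3,6-trimethoxyphenyl)propan-2-ol
Product: 5 1,2,4-trimethoxy-3-(propan-2-yl)benzene
Conditions: Et3SiH, CF3CO2H, CH2Cl2, 0 °C to rt
Reagents that add atoms: none
Why: Ionic hydrogenation: acid ionises the electron-rich tertiary benzylic alcohol and the silane delivers hydride to the cation.

Step 3
Reactants: 5 1,2,4-trimethoxy-3-(propan-2-yl)benzene; 6 succinic anhydride
Product: 7 4-oxo-4-[2,4,5-trimethoxy-3-(propan-2-yl)phenyl]butanoic acid
Conditions: AlCl3, CH2Cl2–CH3NO2, 0 °C; aq. HCl
Reagents that add atoms: none
Why: Friedel–Crafts acylation at the future C8, which is para to one methoxy group and ortho to another, whereas the other free position is activated by one methoxy group only; low temperature limits ether cleavage.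

Step 4
Reactants: 7 4-oxo-4-[2,4,5-trimethoxy-3-(propan-2-yl)phenyl]butanoic acid
Product: 8 4-[2,4,5-trimethoxy-3-(propan-2-yl)phenyl]butanoic acid
Conditions: Et3SiH, CF3CO2H, rt
Reagents that add atoms: none
Why: Ionic hydrogenation of an electron-rich aryl ketone to the methylene group; the carboxylic acid is inert.

Step 5
Reactants: 8 4-[2,4,5-trimethoxy-3-(propan-2-yl)phenyl]butanoic acid
Product: 9 5,7,8-trimethoxy-6-(propan-2-yl)-3,4-dihydronaphthalen-1(2H)-one
Conditions: P2O5 in CH3SO3H, rt
Reagents that add atoms: none
Why: Intramolecular Friedel–Crafts acylation (Haworth ring closure) at the only free aromatic position, the future C9, closes the six-membered ring B.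

Step 6
Reactants: 9 5,7,8-trimethoxy-6-(propan-2-yl)-3,4-dihydronaphthalen-1(2H)-one
Product: 11 5,7,8-trimethoxy-6-(propan-2-yl)-3,4-dihydronaphthalen-1-yl trifluoromethanesulfonate, via potassium enolate 10 (not isolated)
Conditions: KN(SiMe3)2, THF, −78 °C; PhN(SO2CF3)2, −78 to 0 °C; aq. NH4Cl
Reagents that add atoms: N-phenylbis(trifluoromethanesulfonimide), O=S(=O)(N(c1ccccc1)S(=O)(=O)C(F)(F)F)C(F)(F)F
Why: Enolate O-sulfonylation; the ketone has a single α-methylene group, so the enol triflate is formed at C10=C5 only.

Step 7
Reactants: 11 5,7,8-trimethoxy-6-(propan-2-yl)-3,4-dihydronaphthalen-1-yl trifluoromethanesulfonate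
Product: 12 methyl 5,7,8-trimethoxy-6-(propan-2-yl)-3,4-dihydronaphthalene-1-carboxylate
Conditions: Pd(OAc)2 (cat.), Ph2P(CH2)3PPh2, CO (1 atm), MeOH, Et3N, DMF, 70 °C
Reagents that add atoms: carbon monoxide, [C-]#[O+]; methanol, CO
Why: Palladium-catalysed alkoxycarbonylation of an enol triflate (oxidative addition, CO insertion, methanolysis) installs C20 at the ester level.

Step 8
Reactants: 12 methyl 5,7,8-trimethoxy-6-(propan-2-yl)-3,4-dihydronaphthalene-1-carboxylate; 13 tert-butyl propanoate; 14 ethyl formate
Product: 17 racemic formyl diester with CHO on C10 trans to the C5 side chain, via lithium enolate of tert-butyl propanoate 15 (not isolated), via C10 lithium ester enolate 16 (not isolated)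
Conditions: LiN(i-Pr)2, 13, THF, −78 °C; 12, −78 to −40 °C; 14 (excess), −78 °C; AcOH, −78 °C
Reagents that add atoms: none
Why: Michael addition of a lithium ester enolate to the α-aryl enoate gives the benzylic ester enolate 16, which is C-formylated (crossed Claisen condensation with a formate) on the face anti to the new C5 side chain, so that the C10 ester ends cis to the side chain and C5 and C10 are set relative to each other. The hindered C10 ester carbonyl disfavours 1,2-attack, and C4 is left uncontrolled because it is enolised again in step 10.

Step 9
Reactants: 17 racemic formyl diester with CHO on C10 trans to the C5 side chain; 18 vinylmagnesium bromide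
Product: 20 racemic tetralin-fused 1α-vinyl 19,1-lactone with the C10 methyl ester, via hydroxy diester 19 (not isolated)
Conditions: MgBr2·OEt2, CH2Cl2, −78 °C; CH2=CHMgBr (THF), −78 °C; aq. NH4Cl; then CF3CO2H, CH2Cl2, 0 °C
Reagents that add atoms: none
Why: Chelation-controlled 1,2-addition of a Grignard reagent: magnesium bridges the aldehyde and the C10 ester carbonyl, and the vinyl group should enter C1 anti to the C10–CO2Me bond from the side of H-5 while the aldehyde hydrogen takes the crowded slot next to the C11 methoxy group, which places vinyl α. Acid then removes the tert-butyl group and the 5-hydroxy acid closes to the trans-fused δ-lactone (lactonisation).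

Step 10
Reactants: 20 racemic tetralin-fused 1α-vinyl 19,1-lactone with the C10 methyl ester
Product: 23 racemic 11,12,14-trimethoxyabieta-1,8,11,13-tetraene-19,20-dioic acid 20-methyl ester, via silyl ketene acetal 21 (not isolated), via silyl ester 22 (not isolated)
Conditions: KN(SiMe3)2, t-BuMe2SiCl, THF–toluene, −78 °C to rt; toluene, 110 °C, sealed tube (xylene, 140 °C if slow); 1 M HCl, THF
Reagents that add atoms: none
Why: KN(SiMe3)2 removes the only acidic hydrogen (C4–H; C10 carries none) and O-silylation gives the cyclic ketene acetal 21 with the C4=C19 double bond inside the lactone ring. On heating, 21 undergoes a [3,3]-sigmatropic shift in the array C4=C19–O–C1–C2=C3: the vinyl terminus C3 bonds to C4 while C1–O breaks, which gives silyl ester 22 and, after hydrolysis, acid 23. The closest known reaction type is the Ireland–Claisen rearrangement of silyl ketene acetals of δ-lactones that bear a vinyl group on the carbinol carbon, which yields cyclohex-3-enecarboxylic acids. Ring A is closed by this C3–C4 bond inside a boat-like six-centre transition state, because four of the six atoms are tied into the lactone ring; C19–O, C2=C3 and C10–C5 span C1 and C4 like the three bridges of bicyclo[2.2.2]octane. The new stereocentre C4 is controlled by C1: the α-vinyl group can reach only the α face of the ketene acetal, so C3 ends α and the C19 carboxyl β, cis to the C10 ester. The step needs a single site of enolisation, secured by the quaternary C10, and a configurationally pure C1, since the C1 epimer would deliver C3 to the other face. The trans fusion of ring B across C5–C10 forces this bridge out of the eclipsed geometry and twists the boat, so a higher temperature than for monocyclic vinyl lactones is expected. The tert-butyldimethylsilyl group is chosen so that the ketene acetal survives that temperature.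

Step 11
Reactants: 23 racemic 11,12,14-trimethoxyabieta-1,8,11,13-tetraene-19,20-dioic acid 20-methyl ester
Product: 25 11,12,14-trimethoxyabieta-1,8,11,13-tetraene-19,20-dioic acid 20-methyl ester as the single enantiomer that has the configuration of 31, via 1-phenylethylammonium salt 24 (not isolated)
Conditions: 1-phenylethylamine as a single enantiomer, EtOAc–acetone, crystallise to constant rotation; then 1 M HCl, EtOAc
Reagents that add atoms: none
Why: Classical resolution through diastereomeric ammonium salts of a carboxylic acid that is a single racemic diastereomer; mineral acid sets the acid free. Which antipode of the amine gives the less soluble salt of the wanted acid has to be found by trial, and the assignment is confirmed by correlation at 31.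

Step 12
Reactants: 25 11,12,14-trimethoxyabieta-1,8,11,13-tetraene-19,20-dioic acid 20-methyl ester as the single enantiomer
Product: 26 11,12,14-trimethoxyabieta-8,11,13-triene-19,20-dioic acid 20-methyl ester
Conditions: H2 (1–3 atm), 10% Pd/C, EtOAc, rt
Reagents that add atoms: none
Why: Heterogeneous catalytic hydrogenation of the cis-disubstituted C1=C2 alkene; no stereocentre is formed and the arene is untouched.

Step 13
Reactants: 26 11,12,14-trimethoxyabieta-8,11,13-triene-19,20-dioic acid 20-methyl ester
Product: 28 11,12,14-trimethoxyabieta-8,11,13-trien-19,20-olide, via 20-hydroxy acid 27 (not isolated)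
Conditions: LiBHEt3 (excess), THF, 0 °C to rt; 2 M HCl, rt
Reagents that add atoms: none
Why: Chemoselective hydride reduction: the C19 acid is first converted into its lithium carboxylate, which LiBHEt3 does not reduce, while the C20 methyl ester is reduced to the primary alkoxide. On acidification the 1,3-diaxial hydroxy acid 27 closes to the δ-lactone (lactonisation).

Step 14
Reactants: 28 11,12,14-trimethoxyabieta-8,11,13-trien-19,20-olide
Product: 29 11,12,14-trimethoxy-7-oxoabieta-8,11,13-trien-19,20-olide
Conditions: CrO3, AcOH–H2O, rt
Reagents that add atoms: chromium trioxide, O=[Cr](=O)=O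
Why: Benzylic oxidation by hexavalent chromium at C7, the only benzylic methylene group, activated by the ortho and para methoxy groups; the isopropyl methine is shielded between two methoxy groups.

Step 15
Reactants: 29 11,12,14-trimethoxy-7-oxoabieta-8,11,13-trien-19,20-olide
Product: 30 12-methoxy-7,11,14-trioxoabieta-8,12-dien-19,20-olide
Conditions: (NH4)2Ce(NO3)6, MeCN–H2O, 0 °C
Reagents that add atoms: water, O
Why: Oxidative demethylation of a para-dimethoxyarene to the para-quinone by tetravalent cerium; the C12 methoxy group survives as the vinylogous ester of the quinone.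

Step 16
Reactants: 30 12-methoxy-7,11,14-trioxoabieta-8,12-dien-19,20-olide
Product: 31 (4S,5R,10R)-11,14-dihydroxy-12-methoxy-7-oxoabieta-8,11,13-trien-19,20-olide
Conditions: Na2S2O4, EtOAc–H2O, rt, under argon
Reagents that add atoms: none
Why: Two-electron reduction of the quinone to the hydroquinone by dithionite; the aryl ketone and the lactone are inert, and the C14 hydroxyl is stabilised by hydrogen bonding to the C7 carbonyl.

## Compound list

1 | 1,2,4-trimethoxybenzene | COc1ccc(OC)c(OC)c1 | starting material
2 | acetone | CC(C)=O | starting material
3 | (2,3,6-trimethoxyphenyl)lithium | [Li]c1c(OC)ccc(OC)c1OC | intermediate (not isolated)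
4 | 2-(2,3,6-trimethoxyphenyl)propan-2-ol | COc1ccc(OC)c(C(C)(C)O)c1OC | intermediate
5 | 1,2,4-trimethoxy-3-(propan-2-yl)benzene | COc1ccc(OC)c(C(C)C)c1OC | intermediate
6 | succinic anhydride | O=C1CCC(=O)O1 | starting material
7 | 4-oxo-4-[2,4,5-trimethoxy-3-(propan-2-yl)phenyl]butanoic acid | OC(=O)CCC(=O)c1cc(OC)c(OC)c(C(C)C)c1OC | intermediate
8 | 4-[2,4,5-trimethoxy-3-(propan-2-yl)phenyl]butanoic acid | OC(=O)CCCc1cc(OC)c(OC)c(C(C)C)c1OC | intermediate
9 | 5,7,8-trimethoxy-6-(propan-2-yl)-3,4-dihydronaphthalen-1(2H)-one | O=C1CCCc2c1c(OC)c(OC)c(C(C)C)c2OC | intermediate
10 | potassium 5,7,8-trimethoxy-6-(propan-2-yl)-3,4-dihydronaphthalen-1-olate | [K+].[O-]C1=CCCc2c1c(OC)c(OC)c(C(C)C)c2OC | intermediate (not isolated)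
11 | 5,7,8-trimethoxy-6-(propan-2-yl)-3,4-dihydronaphthalen-1-yl trifluoromethanesulfonate | O=S(=O)(OC1=CCCc2c1c(OC)c(OC)c(C(C)C)c2OC)C(F)(F)F | intermediate
12 | methyl 5,7,8-trimethoxy-6-(propan-2-yl)-3,4-dihydronaphthalene-1-carboxylate | COC(=O)C1=CCCc2c1c(OC)c(OC)c(C(C)C)c2OC | intermediate
13 | tert-butyl propanoate | CCC(=O)OC(C)(C)C | starting material
14 | ethyl formate | CCOC=O | starting material
15 | lithium enolate of tert-butyl propanoate (methyl cis to O-tert-butyl) | [Li+].C/C=C(\OC(C)(C)C)[O-] | intermediate (not isolated)
16 | C10 lithium ester enolate of the conjugate adduct (racemic, both C4 epimers) | COc1c(OC)c2c(c(OC)c1C(C)C)CC[C@@H](C(C)C(=O)OC(C)(C)C)C2=C([O-])OC.[Li+] | intermediate (not isolated)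
17 | methyl 2-(1-tert-butoxy-1-oxopropan-2-yl)-1-formyl-5,7,8-trimethoxy-6-(propan-2-yl)-1,2,3,4-tetrahydronaphthalene-1-carboxylate; racemic, CHO trans to the side chain (C10 ester β, side chain β, H-5 α), both C4 epimers | COc1c(OC)c2c(c(OC)c1C(C)C)CC[C@@H](C(C)C(=O)OC(C)(C)C)[C@]2(C(=O)OC)C=O | intermediate
18 | vinylmagnesium bromide | C=C[Mg]Br | starting material
19 | hydroxy diester: as 17 with CH(OH)CH=CH2 on C10 in place of CHO, C1 configured as in 20; racemic | COc1c(OC)c2c(c(OC)c1C(C)C)CC[C@@H](C(C)C(=O)OC(C)(C)C)[C@]2(C(=O)OC)[C@H](O)C=C | intermediate (not isolated)
20 | vinyl lactone: δ-lactone C19(=O)–O–C1 trans-fused to the tetralin at C5–C10, vinyl on C1 α (anti to the 10β-CO2Me), H-5 α, methyl on C4 (both epimers); racemic | COc1c(OC)c2c(c(OC)c1C(C)C)CC[C@@H]1[C@]2(C(=O)OC)[C@@H](C=C)OC(=O)C1C | intermediate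
21 | tert-butyldimethylsilyl ketene acetal of 20 (C4=C19); racemic | COc1c(OC)c2c(c(OC)c1C(C)C)CC[C@@H]1[C@]2(C(=O)OC)[C@@H](C=C)OC(O[Si](C)(C)C(C)(C)C)=C1C | intermediate (not isolated)
22 | 19-(tert-butyldimethylsilyl) 20-methyl 11,12,14-trimethoxyabieta-1,8,11,13-tetraene-19,20-dioate; racemic | COc1c(OC)c2c(c(OC)c1C(C)C)CC[C@@H]1[C@]2(C(=O)OC)C=CC[C@]1(C)C(=O)O[Si](C)(C)C(C)(C)C | intermediate (not isolated)
23 | 11,12,14-trimethoxyabieta-1,8,11,13-tetraene-19,20-dioic acid 20-methyl ester (C19 acid β, C20 ester β, H-5 α); racemic | COc1c(OC)c2c(c(OC)c1C(C)C)CC[C@@H]1[C@]2(C(=O)OC)C=CC[C@]1(C)C(=O)O | intermediate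
24 | 1-phenylethylammonium salt of 25 (one antipode of the amine, its stereocentre left unspecified in the SMILES) | COc1c(OC)c2c(c(OC)c1C(C)C)CC[C@@H]1[C@]2(C(=O)OC)C=CC[C@]1(C)C(=O)[O-].CC([NH3+])c1ccccc1 | intermediate (not isolated)
25 | 11,12,14-trimethoxyabieta-1,8,11,13-tetraene-19,20-dioic acid 20-methyl ester, single enantiomer with the configuration of 31 | COc1c(OC)c2c(c(OC)c1C(C)C)CC[C@@H]1[C@]2(C(=O)OC)C=CC[C@]1(C)C(=O)O | intermediate
26 | 11,12,14-trimethoxyabieta-8,11,13-triene-19,20-dioic acid 20-methyl ester | COc1c(OC)c2c(c(OC)c1C(C)C)CC[C@@H]1[C@]2(C(=O)OC)CCC[C@]1(C)C(=O)O | intermediate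
27 | 20-hydroxy-11,12,14-trimethoxyabieta-8,11,13-trien-19-oic acid | COc1c(OC)c2c(c(OC)c1C(C)C)CC[C@@H]1[C@]2(CO)CCC[C@]1(C)C(=O)O | intermediate (not isolated)
28 | 11,12,14-trimethoxyabieta-8,11,13-trien-19,20-olide | COc1c(OC)c2c(c(OC)c1C(C)C)CC[C@@H]1[C@]23CCC[C@]1(C)C(=O)OC3 | intermediate
29 | 11,12,14-trimethoxy-7-oxoabieta-8,11,13-trien-19,20-olide | COc1c(OC)c2c(c(OC)c1C(C)C)C(=O)C[C@@H]1[C@]23CCC[C@]1(C)C(=O)OC3 | intermediate
30 | 12-methoxy-7,11,14-trioxoabieta-8,12-dien-19,20-olide (11,14-quinone) | COC=1C(=O)C2=C(C(=O)C1C(C)C)C(=O)C[C@@H]1[C@]23CCC[C@]1(C)C(=O)OC3 | intermediate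
31 | (4S,5R,10R)-11,14-dihydroxy-12-methoxy-7-oxoabieta-8,11,13-trien-19,20-olide | COc1c(O)c2c(c(O)c1C(C)C)C(=O)C[C@@H]1[C@]23CCC[C@]1(C)C(=O)OC3 | target

Total step count: 16. Longest linear sequence: 16 steps (1 to 31).

## Least certain steps

Step 10 (key step). The rearrangement may be too slow: the trans fusion of ring B across C5–C10 resists the near-eclipsed geometry of the boat-like array. At the temperature then needed, migration of silicon from oxygen to carbon or hydrolysis of the ketene acetal could compete.
Fallback: ring A is closed by olefin metathesis instead, setting out from 17 and returning at 23. Wittig methylenation of the formyl group (Ph3P=CH2, THF) gives the C10-vinyl diester F1. LiN(i-Pr)2 then allyl bromide alkylates C4, the only enolisable position, to the quaternary allyl ester F2 as both C4 epimers. RuCl2(=CHPh)(PCy3)(H2IMes) (second-generation Grubbs catalyst) joins the C10 vinyl and C4 allyl groups to the cyclohexene tert-butyl ester F3, where the C4 epimers are separated. CF3CO2H cleaves the tert-butyl ester to 23. The price is that C4 is no longer set by relay from C1.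

Step 8. Proton transfer may win over C–C bond formation: the peri methoxy group twists the C10 ester out of conjugation, so the ester enolate may deprotonate the allylic C6 position of 12 or add only slowly. Loss of the formyl group by retro-Claisen cleavage is a second risk.
Fallback: the C4–C5 bond is made by a radical conjugate addition (Giese reaction) under neutral conditions, setting out from 12 and returning at 17. tert-Butyl 2-bromopropanoate, Bu3SnH and azobisisobutyronitrile in benzene at 80 °C add the α-ester radical to C5 and give the C10–H diester F4 after hydrogen transfer to the benzylic radical. LiN(i-Pr)2 then deprotonates C10 selectively, and 14 formylates the enolate anti to the side chain to give 17.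

Step 9. Facial selectivity at C1 may be poor if the magnesium chelate does not dominate and a non-chelated (Felkin-type) approach competes. The C1 epimer would later deliver C3 to the wrong face of C4.
Fallback: C1 is corrected under thermodynamic control, setting out from 17 and returning at 20. The epimer mixture from the addition contains the 1β-vinyl lactone F5. Pd(PPh3)4 (cat.) in THF at 60 °C ionises the allylic C1–O bond to a π-allylpalladium carboxylate, which recloses reversibly; there is no β-hydrogen on C10, so elimination is excluded. This should converge on 20, in which the vinyl group is axial and the small hydrogen, not the vinyl group, faces the C11 methoxy group.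

Step 11. Crystallisation may fail to discriminate: the diastereomeric salts may co-crystallise or stay oily, because the carboxyl group is buried between C10 and the ring.
Fallback: the enantiomers are separated by preparative chromatography on a polysaccharide-carbamate chiral stationary phase, setting out from 23 and returning at 25. No new compound is formed.

Step 14. Over-oxidation is possible: hexavalent chromium may attack the electron-rich arene (demethylation towards a quinone before C7 is oxidised) or the isopropyl methine.
Fallback: C7 is oxidised by hydride abstraction, setting out from 28 and returning at 29. 2,3-Dichloro-5,6-dicyano-1,4-benzoquinone in CH2Cl2–H2O removes a benzylic hydride from C7, water traps the cation to give the 7-hydroxy lactone F6, and Dess–Martin periodinane oxidises F6 to 29.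

## Further compounds

F1 | step 10 | C10-vinyl diester: as 17 with CH=CH2 in place of CHO; racemic | COc1c(OC)c2c(c(OC)c1C(C)C)CC[C@@H](C(C)C(=O)OC(C)(C)C)[C@]2(C(=O)OC)C=C
F2 | step 10 | C4-allylated diester: as F1 with an allyl group on C4; racemic, both C4 epimers | COc1c(OC)c2c(c(OC)c1C(C)C)CC[C@@H](C(C)(CC=C)C(=O)OC(C)(C)C)[C@]2(C(=O)OC)C=C
F3 | step 10 | 19-tert-butyl 20-methyl 11,12,14-trimethoxyabieta-1,8,11,13-tetraene-19,20-dioate; racemic | COc1c(OC)c2c(c(OC)c1C(C)C)CC[C@@H]1[C@]2(C(=O)OC)C=CC[C@]1(C)C(=O)OC(C)(C)C
F4 | step 8 | methyl 2-(1-tert-butoxy-1-oxopropan-2-yl)-5,7,8-trimethoxy-6-(propan-2-yl)-1,2,3,4-tetrahydronaphthalene-1-carboxylate; racemic, epimers at C10 and C4 | COc1c(OC)c2c(c(OC)c1C(C)C)CC[C@@H](C(C)C(=O)OC(C)(C)C)C2C(=O)OC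
F5 | step 9 | C1 epimer of 20 (vinyl β, syn to the C10 ester); racemic | COc1c(OC)c2c(c(OC)c1C(C)C)CC[C@@H]1[C@]2(C(=O)OC)[C@H](C=C)OC(=O)C1C
F0 | step 11 | none | none
F6 | step 14 | 7-hydroxy-11,12,14-trimethoxyabieta-8,11,13-trien-19,20-olide (C7 epimers) | COc1c(OC)c2c(c(OC)c1C(C)C)C(O)C[C@@H]1[C@]23CCC[C@]1(C)C(=O)OC3
A1 | alternative 1 | tetracyclic C11 pinacol arylboronate with C7 ketone, C12 methoxy and 19,20-lactone | COc1c(B4OC(C)(C)C(C)(C)O4)c2c(cc1)C(=O)C[C@@H]1[C@]23CCC[C@]1(C)C(=O)OC3
A2 | alternative 1 | 6-acyl-3-methoxy-2-pyrone tethered through C7–C6–C5 to the ring A lactone with a C10 alkynyl pinacolboronate | COc1ccc(oc1=O)C(=O)C[C@@H]1[C@@]3(C#CB2OC(C)(C)C(C)(C)O2)CCC[C@]1(C)C(=O)OC3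
A3 | alternative 2 | tricyclic 11,14-hydroquinone with C5=C6 alkene, C20 silyl ether and C19 tert-butyl ester | COc1c(O)c2c(c(O)c1C(C)C)CC=C1[C@]2(CO[Si](C)(C)C(C)(C)C)CCC[C@]1(C)C(=O)OC(C)(C)C
A4 | alternative 2 | tert-butyl 1-methyl-3-[(tert-butyldimethylsilyloxy)methyl]-2-vinylcyclohex-2-ene-1-carboxylate (diene) | C=CC1=C(CO[Si](C)(C)C(C)(C)C)CCC[C@]1(C)C(=O)OC(C)(C)C
A5 | alternative 2 | 2-methoxy-3-(propan-2-yl)-1,4-benzoquinone | COC1=C(C(C)C)C(=O)C=CC1=O
A6 | alternative 3 | O11–Si–C20 diethyloxasilinane of methyl 12-methoxyabieta-8,11,13-trien-19-oate | COc1c2c3c(cc1C(C)C)CC[C@@H]1[C@]3(C[Si](CC)(CC)O2)CCC[C@]1(C)C(=O)OC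
A7 | alternative 3 | methyl 11-(diethylsilyloxy)-12-methoxyabieta-8,11,13-trien-19-oate | COc1c(O[SiH](CC)CC)c2c(cc1C(C)C)CC[C@@H]1[C@]2(C)CCC[C@]1(C)C(=O)OC
A8 | alternative 3 | podocarpic acid | Oc1cc2c(cc1)CC[C@@H]1[C@]2(C)CCC[C@]1(C)C(=O)O
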